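- The constants set how fast each step runs, but before you use them, write down what the charges demand of the flasks below.

| flask | substrate | partner | time | remark | temperature |
|---|---|---|---|---|---|
| Saturday's | 10 mM | 9.00 mM | 20 s | at 45 °C until 10 s, from then on at 25 °C |  |
| Friday's | 10 mM | 9.00 mM | 20 s |  | 25 °C |
| Tuesday's | 10 mM | 9.00 mM | 20 s |  | 45 °C |

    substrate + partner → target, rate k1*[substrate]^2*[partner]^0.5 (k1 = 780 L¹·⁵ mol⁻¹·⁵ s⁻¹, Ea1 = 36.0 kJ mol⁻¹)
    substrate + target → side product (k2 = 1.3 L mol⁻¹ s⁻¹, Ea2 = 40.0 kJ mol⁻¹)
    (constants at 25 °C)

- a species is counted by the substrate in it: one side product counts as two
- the list of constants is for 25 °C, to be carried to other temperatures by the activation energies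

* the flask with the highest amount of target, in percent of the substrate charged ("all alike" if they lie within 1.5 percentage points) (Saturday's / Friday's / Tuesday's / all alike)
* final target, as a percentage of the substrate charged, in Saturday's
* final target, as a percentage of the substrate charged, in Friday's
* final target, as a percentage of the substrate charged, in Tuesday's

- Each target holds one partner and one substrate, and each side product holds one partner and two substrates. Eliminating the side product from the two balances gives, at any moment, c(target) = 2 c(partner, charged) − c(substrate, charged) + c(substrate) − 2 c(partner).
- The charged part, taken as a share of the substrate charged, I call the anchor 80.0%. What is left then tells you how far target stands from it: c(substrate) − 2 c(partner), over the substrate charged.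
- Now turn the question round. For one flask to stand out, its leftover term would have to differ from the others' by more than 1.5 percentage points of the substrate charged.
- Heating speeds step 1 by 2.5 and step 2 by 2.8, so k2/k1 shifts by a factor of just 1.11. Dividing one rate by the other removes time, so I expect the flasks to walk nearly one path, the hot ones faster.
- At 25 °C the starting time of step 1 is 1.35 s, much shorter than the 20 s of the run. That time lengthens as the charges fall, so this is a rough guide.
- I therefore commit to the anchor and expect no flask to stand out: 80.0% in Saturday's, 80.0% in Friday's and 80.0% in Tuesday's.
- The forecast, “integrated by hand with Simpson steps”, gives 80% for Saturday's, 79.6% for Friday's and 79.7% for Tuesday's, and its verdict is all alike.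
- The simulation gives 80.0% for Saturday's, 79.6% for Friday's and 79.8% for Tuesday's, so the verdict is all alike.
- In Friday's, step 1 uses substrate 58 times as fast as step 2 at 1.16 s and 2.3 times as fast at 20.0 s, when the half-life of target by step 2 is 7.2 min, far longer than the 20 s run. With substrate at 12.3% and partner at 7.06% of its own charge, the anchor reckoning returns 79.6% for Friday's.
- Take the neighbour of Friday's charged with 17 mM of substrate: its anchor falls to 5.88%. The simulation ends this flask with partner, the limiting reagent, at 0%, substrate at 38.1% and target at 44.0%, which is the anchor plus that leftover substrate.

The numbers stand for no real mixture; what happens was integrated by code.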